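Labels: chain carbons c1 to c9 run from the ring A alkyne to the lactone (CH3 on c1 and c8, c9 is the exocyclic CH). The lactone carbons are Cα (carries the ring B vinyl group), Cβ and Cγ.
Cuts, last-made bond first: c5=c6 (Julia-Kocienski), Cα-vinyl (Stille), Cβ-Cγ plus O-Cγ (Sonogashira coupling with lactonisation), c2-c3 plus c1-CH3 (methylalumination with Negishi coupling), ring A C(sp2)-C(sp) (diynylzinc coupling).
Enabling feature: c1=c2 is an E-trisubstituted alkene with its methyl on c1, and c1 is bonded directly to the C≡C on ring A. It is therefore the syn methyl/metal adduct of the terminal triple bond of a ring A buta-1,3-diyne. The inner triple bond, walled in by the gem-dimethyl carbon and the vinylic methyl of ring A, remains as the alkyne of the target.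
Forward: one enol triflate 5 supplies both six-membered rings. Ring A is grown diyne, c5 ester, c5 aldehyde 18. On ring B the oxirane is closed and a vinylstannane installed. The lactone ring is closed on the c6-c9 enyne sulfone and joined to ring B, the halves are united at c5=c6, and both silyl groups are removed last.
Stereochemistry: both ring carbinol centres descend from enzymatic reduction of ketoisophorone and substrate-controlled ketone hydrogenation (actinol 3). Both oxirane centres come from Sharpless epoxidation with D-(-)-diethyl tartrate. Alkene geometry comes from syn carbometalation, retentive couplings, syn hydrostannation, anti oxymetalation (Z at c9=Cγ), the purchased E-enynol 25 and equilibration at c5=c6.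

Key step: step 9

Assumption: the SMILES is read as E at c1=c2, c3=c4, c5=c6, c7=c8 and the ring B vinyl group and Z at c9=Cγ (c8 cis to the ring oxygen); compounds 1, 6, 11, 25 and 28 are taken as purchasable.

Step 1
Reactants: 1 ketoisophorone (2,6,6-trimethylcyclohex-2-ene-1,4-dione)
Product: 2 (6R)-2,2,6-trimethylcyclohexane-1,4-dione
Conditions: ene-reductase OYE2, NADP+ (cat.), glucose dehydrogenase, D-glucose, phosphate buffer pH 7, tBuOMe overlay, 30 °C, short contact time
Reagents that add atoms: none
Why: Biocatalytic conjugate reduction by an old yellow enzyme adds flavin hydride and a tyrosine proton trans across the activated enedione C=C, and the binding pocket sets the 6R methyl centre in what is a benchmark reaction of this enzyme class on this very substrate.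

Step 2
Reactants: 2 (6R)-2,2,6-trimethylcyclohexane-1,4-dione
Product: 3 (4R,6R)-4-hydroxy-2,2,6-trimethylcyclohexanone (actinol)
Conditions: H2, Raney Ni, MeOH, rt; recrystallisation
Reagents that add atoms: none
Why: Heterogeneous ketone hydrogenation picks the open C4 carbonyl over C1 (flanked by the quaternary carbon and the methine) and delivers hydrogen to the face remote from the axial C2 methyl, so the axial 4R alcohol trans to the C6 methyl should prevail, and recrystallisation removes the cis epimer and any minor enantiomer.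

Step 3
Reactants: 3 actinol
Product: 4 (4R,6R)-4-(tert-butyldimethylsilyloxy)-2,2,6-trimethylcyclohexanone
Conditions: TBSCl, imidazole, DMF, rt
Reagents that add atoms: tert-butyldimethylsilyl chloride, CC(C)(C)[Si](C)(C)Cl
Why: Imidazole-promoted silylation of a secondary alcohol gives an ether that withstands the amide base, organometallic, hydride, peroxide and palladium steps ahead and falls to fluoride at the end.

Step 4
Reactants: 4 silyl ether of actinol
Product: 5 (4R)-4-(tert-butyldimethylsilyloxy)-2,6,6-trimethylcyclohex-1-en-1-yl trifluoromethanesulfonate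
Conditions: LiN(iPr)2, THF, -78 °C; PhNTf2, -78 °C to rt
Reagents that add atoms: N-phenylbis(trifluoromethanesulfonimide), O=S(=O)(C(F)(F)F)N(c1ccccc1)S(=O)(=O)C(F)(F)F
Why: Enol triflate formation is unambiguous because C6 is the only enolisable position, the single tetrasubstituted enolate is O-sulfonylated, the C6 centre is deleted and the remote C4 centre, which cannot undergo β-elimination, is untouched.

Step 5
Reactants: 6 1,4-bis(trimethylsilyl)buta-1,3-diyne; 5 enol triflate
Product: 9 tert-butyldimethyl{[(1R)-3,5,5-trimethyl-4-(4-trimethylsilylbuta-1,3-diyn-1-yl)cyclohex-3-en-1-yl]oxy}silane, via lithium diynide 7 (not isolated), via diynylzinc bromide 8 (not isolated)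
Conditions: 6, MeLi·LiBr (1 equiv), THF, 0 °C to rt; ZnBr2, 0 °C; 5, Pd(PPh3)4 (5 mol %), THF-DMF, 50 °C
Reagents that add atoms: none
Why: Methyllithium cleaves one C-Si bond of the symmetric diyne, ZnBr2 converts the lithium diynide into the zinc reagent, and Negishi alkynylation of the enol triflate under zerovalent palladium forms the ring-alkyne bond without isolating a volatile terminal diyne and without copper-induced homocoupling.

Step 6
Reactants: 9 silylated ring A diyne
Product: 10 tert-butyl{[(1R)-4-(buta-1,3-diyn-1-yl)-3,5,5-trimethylcyclohex-3-en-1-yl]oxy}dimethylsilane (ring A terminal diyne)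
Conditions: K2CO3 (cat.), MeOH-THF, 0 °C; used at once
Reagents that add atoms: none
Why: Carbonate-catalysed methanolysis (protiodesilylation) of the alkynyl-silicon bond is far faster than attack on the hindered tert-butyldimethylsilyl ether.

Step 7
Reactants: 11 ethyl propiolate
Product: 12 ethyl (Z)-3-iodoacrylate
Conditions: NaI, AcOH, 70 °C
Reagents that add atoms: sodium iodide, [Na+].[I-]
Why: Conjugate hydroiodination of an ynoate proceeds by iodide addition and anti protonation of the allenolate, which gives the Z-iodide as kinetic product.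

Step 8
Reactants: 12 ethyl (Z)-3-iodoacrylate
Product: 13 ethyl (E)-3-iodoacrylate
Conditions: HI (57 % aq., cat.), toluene, 80 °C
Reagents that add atoms: none
Why: Acid-catalysed addition-elimination of hydrogen iodide equilibrates the β-iodoacrylate to the thermodynamically preferred E isomer.

Step 9
Reactants: 10 ring A terminal diyne; 13 ethyl (E)-3-iodoacrylate
Product: 16 ethyl (2E,4E)-7-[(4R)-4-(tert-butyldimethylsilyloxy)-2,6,6-trimethylcyclohex-1-en-1-yl]-5-methylhepta-2,4-dien-6-ynoate (ring A dienynoate), via alkenylalane 14 (not isolated), via alkenylzinc chloride 15 (not isolated)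
Conditions: AlMe3 (3 equiv), Cp2ZrCl2 (0.3 equiv), ClCH2CH2Cl, 0 °C to rt; volatiles removed in vacuo; THF, ZnCl2 (1 equiv), 13, Pd(PPh3)4 (5 mol %), rt
Reagents that add atoms: trimethylaluminium, C[Al](C)C
Why: Cp2ZrCl2 and AlMe3 form a methylzirconocene-aluminium species that adds methyl and metal syn across the terminal C≡C of 10, methyl to the inner carbon c1 and metal to c2, and Zr/Al exchange leaves alkenylalane 14 with the ring A alkynyl group trans to aluminium. After the excess AlMe3 has been pumped off so that it cannot methylate 13, ZnCl2 takes over the alkenyl group (15), zerovalent palladium inserts into the C-I bond of 13, and transmetalation and reductive elimination join c2 to c3 with retention on both partners, so 16 should be the E,E-dienynoate. The closest known reaction type is the zirconium-catalysed methylalumination of 1-alkynes, conjugated enynes and diynes included, followed by palladium- and zinc-cocatalysed Negishi alkenyl-alkenyl coupling. No ring closes and no stereocentre is formed, and the silyl ether is a spectator. The step needs three selectivities: the terminal triple bond must react instead of the internal one, which the gem-dimethyl carbon and the vinylic methyl of ring A secure by blocking the inner alkyne; methyl must go to c1, which is the normal bias of the catalyst for 1-alkynes; and carbometalation must outrun metalation of the acidic diyne C-H, which excess AlMe3 in a chlorinated solvent favours.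

Step 10
Reactants: 16 ring A dienynoate
Product: 17 (2E,4E)-7-[(4R)-4-(tert-butyldimethylsilyloxy)-2,6,6-trimethylcyclohex-1-en-1-yl]-5-methylhepta-2,4-dien-6-yn-1-ol
Conditions: iBu2AlH (2.5 equiv), CH2Cl2, -78 °C; aq. potassium sodium tartrate
Reagents that add atoms: none
Why: Hydride reduction of a conjugated ester with iBu2AlH is a clean 1,2-process at low temperature, where neither hydroalumination of the hindered alkyne nor loss of the silyl ether competes.

Step 11
Reactants: 17 ring A dienynol
Product: 18 (2E,4E)-7-[(4R)-4-(tert-butyldimethylsilyloxy)-2,6,6-trimethylcyclohex-1-en-1-yl]-5-methylhepta-2,4-dien-6-ynal (c5 aldehyde)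
Conditions: MnO2, CH2Cl2, rt, dark
Reagents that add atoms: none
Why: Allylic oxidation with activated MnO2 is selective for the dienylic primary alcohol and stops at the aldehyde without E/Z scrambling.

Step 12
Reactants: 5 enol triflate
Product: 19 methyl (4R)-4-(tert-butyldimethylsilyloxy)-2,6,6-trimethylcyclohex-1-ene-1-carboxylate
Conditions: CO (1 atm), Pd(OAc)2 (5 mol %), PPh3, Et3N, MeOH-DMF, 60 °C
Reagents that add atoms: carbon monoxide, [C-]#[O+]; methanol, CO
Why: Palladium-catalysed methoxycarbonylation of an enol triflate proceeds by oxidative addition, CO insertion and methanolysis of the acylpalladium species, and small CO copes well with the hindered ring position.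

Step 13
Reactants: 19 ring ester
Product: 20 [(4R)-4-(tert-butyldimethylsilyloxy)-2,6,6-trimethylcyclohex-1-en-1-yl]methanol
Conditions: iBu2AlH (2.5 equiv), toluene, -78 to 0 °C; aq. potassium sodium tartrate
Reagents that add atoms: none
Why: Hydride reduction of the α,β-unsaturated ester with iBu2AlH gives the primary allylic alcohol needed as the handle for directed epoxidation.

Step 14
Reactants: 20 ring allylic alcohol
Product: 21 [(1R,4S,6R)-4-(tert-butyldimethylsilyloxy)-2,2,6-trimethyl-7-oxabicyclo[4.1.0]heptan-1-yl]methanol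
Conditions: Ti(OiPr)4 (0.2 equiv), D-(-)-diethyl tartrate (0.25 equiv), tBuOOH, 4 Å MS, CH2Cl2, -20 °C
Reagents that add atoms: tert-butyl hydroperoxide, CC(C)(C)OO
Why: In the Sharpless asymmetric epoxidation the titanium-tartrate complex binds the primary alcohol and transfers peroxide oxygen to one alkene face, and the D-(-)-tartrate, which turns E-2-alken-1-ols into 2R,3R epoxy alcohols, sets C1 and C6 together as 1R,6R, the face anti to the silyloxy group and hence also the sterically matched one.

Step 15
Reactants: 21 epoxy alcohol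
Product: 22 (1S,4S,6R)-4-(tert-butyldimethylsilyloxy)-2,2,6-trimethyl-7-oxabicyclo[4.1.0]heptane-1-carbaldehyde
Conditions: nPr4NRuO4 (5 mol %), NMO, 4 Å MS, CH2Cl2, rt
Reagents that add atoms: none
Why: The Ley-Griffith oxidation is neutral and anhydrous, so the acid-sensitive oxirane survives and the aldehyde, which has no α-hydrogen, cannot epimerise (the descriptor at C1 changes only through ligand priority).

Step 16
Reactants: 22 epoxy aldehyde
Product: 23 tert-butyl{[(1R,4S,6R)-1-ethynyl-2,2,6-trimethyl-7-oxabicyclo[4.1.0]heptan-4-yl]oxy}dimethylsilane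
Conditions: dimethyl (1-diazo-2-oxopropyl)phosphonate, K2CO3, MeOH, 0 °C to rt
Reagents that add atoms: dimethyl (1-diazo-2-oxopropyl)phosphonate, CC(=O)C(=[N+]=[N-])P(=O)(OC)OC
Why: In the Ohira-Bestmann variant of the Seyferth-Gilbert homologation methanolysis releases the diazomethylphosphonate, its anion adds to the non-enolisable aldehyde, and loss of phosphate and nitrogen with a 1,2-hydrogen shift gives the terminal alkyne, the fully substituted oxirane being inert to carbonate in methanol.

Step 17
Reactants: 23 epoxy alkyne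
Product: 24 tributyl{(E)-2-[(1S,4S,6R)-4-(tert-butyldimethylsilyloxy)-2,2,6-trimethyl-7-oxabicyclo[4.1.0]heptan-1-yl]ethenyl}stannane
Conditions: Bu3SnH, PdCl2(PPh3)2 (2 mol %), THF, 0 °C
Reagents that add atoms: tributyltin hydride, CCCC[SnH](CCCC)CCCC
Why: Palladium-catalysed hydrostannation adds H and Sn syn and places tin on the terminal carbon because the inner alkyne carbon adjoins the quaternary oxirane carbon, which gives the E-stannane, and fast Sn-H addition is expected to outrun ionisation of the propargylic oxirane by zerovalent palladium.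

Step 18
Reactants: 25 (E)-3-methylpent-2-en-4-yn-1-ol
Product: 26 2-{[(2E)-3-methylpent-2-en-4-yn-1-yl]sulfanyl}-1,3-benzothiazole
Conditions: 2-mercaptobenzothiazole, PPh3, DIAD, THF, 0 °C
Reagents that add atoms: 2-mercaptobenzothiazole, Sc1nc2ccccc2s1
Why: Mitsunobu thioetherification of a primary allylic alcohol with the acidic heteroaryl thiol is a direct SN2 displacement that leaves the purchased E geometry of c7=c8 intact.

Step 19
Reactants: 26 enyne sulfide
Product: 27 2-{[(2E)-3-methylpent-2-en-4-yn-1-yl]sulfonyl}-1,3-benzothiazole (c6-c9 enyne sulfone)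
Conditions: H2O2 (30 %), (NH4)6Mo7O24·4H2O (10 mol %), EtOH, 0 °C to rt
Reagents that add atoms: hydrogen peroxide, OO
Why: Molybdate-catalysed peroxide oxidation takes the sulfide through the sulfoxide to the sulfone much faster than it attacks the electron-poor conjugated enyne.

Step 20
Reactants: 28 propiolic acid
Product: 29 (E)-2,3-dibromoprop-2-enoic acid
Conditions: Br2, LiBr, AcOH, rt, dark
Reagents that add atoms: bromine, BrBr
Why: Bromide-assisted ionic bromination of an alkyne is an anti addition, so the two bromines end up trans and the β-bromine lies cis to the carboxyl group as the later ring closure requires.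

Step 21
Reactants: 27 enyne sulfone; 29 (E)-2,3-dibromoprop-2-enoic acid
Product: 31 (5Z)-5-[(2E)-4-(1,3-benzothiazol-2-ylsulfonyl)-2-methylbut-2-en-1-ylidene]-3-bromofuran-2(5H)-one, via bromodienynoic acid 30 (not isolated)
Conditions: 29 (1.2 equiv), Pd(PPh3)4 (5 mol %), CuI (5 mol %), Et3N, MeCN, rt, dark
Reagents that add atoms: none
Why: In this tandem Sonogashira coupling and 5-exo-dig lactonisation zerovalent palladium inserts preferentially into the more electrophilic and less hindered β C-Br bond, and in enynoic acid 30 the cis carboxylate adds anti across the metal-activated triple bond at Cγ, which closes the five-membered lactone, fixes Z at c9=Cγ and keeps the α-bromide for the next step.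

Step 22
Reactants: 31 bromobutenolide sulfone; 24 ring B vinylstannane
Product: 32 (5Z)-5-[(2E)-4-(1,3-benzothiazol-2-ylsulfonyl)-2-methylbut-2-en-1-ylidene]-3-{(E)-2-[(1S,4S,6R)-4-(tert-butyldimethylsilyloxy)-2,2,6-trimethyl-7-oxabicyclo[4.1.0]heptan-1-yl]ethenyl}furan-2(5H)-one
Conditions: Pd2(dba)3·CHCl3 (2.5 mol %), AsPh3 (20 mol %), NMP, rt to 40 °C, dark
Reagents that add atoms: none
Why: In this Stille coupling the α-bromobutenolide is an activated alkenyl halide, the weakly donating arsine speeds transmetalation so that the reaction runs near room temperature under neutral conditions that spare the acidic allylic sulfone, the lactone and the oxirane, and the E geometry of the stannane is retained.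

Step 23
Reactants: 18 c5 aldehyde; 32 ring B butenolide sulfone
Product: 34 bis(tert-butyldimethylsilyl) ether of the target (all-E chain and Z ylidene), via c5=c6 Z isomer 33 (not isolated)
Conditions: NaN(SiMe3)2 added to 18 + 32, THF, -78 °C, dark; crude product in benzene, rt, diffuse daylight
Reagents that add atoms: none
Why: In the Julia-Kocienski olefination the sulfonyl carbanion, generated in the presence of the aldehyde, adds through c6 to the formyl carbon c5, Smiles transfer of the benzothiazolyl group and loss of SO2 and benzothiazolone create c5=c6, and since allylic benzothiazolyl sulfones and enals tend to give the Z alkene first, the crude polyene (33) is left to relax at this unhindered disubstituted position to the preferred E form while the Z ylidene bond, already the stable lactone isomer, stays put.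

Step 24
Reactants: 34 bis-silyl ether
Product: 35 target CNP0180336.1
Conditions: Bu4NF, AcOH (1:1), THF, 0 °C to rt, dark
Reagents that add atoms: none
Why: Fluoride-induced desilylation removes both secondary silyl ethers, and the acetic acid buffer keeps the medium from opening the lactone by alkoxide while remaining too weak to rearrange the vinyl oxirane, so no stereocentre or alkene is affected.

Compound list
1 | ketoisophorone, 2,6,6-trimethylcyclohex-2-ene-1,4-dione | CC1=CC(=O)CC(C)(C)C1=O | starting material
2 | (6R)-2,2,6-trimethylcyclohexane-1,4-dione | C[C@H]1C(=O)C(C)(C)CC(=O)C1 | intermediate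
3 | (4R,6R)-4-hydroxy-2,2,6-trimethylcyclohexanone (actinol, OH trans to the C6 methyl) | C[C@H]1C(=O)C(C)(C)C[C@H](O)C1 | intermediate
4 | (4R,6R)-4-(tert-butyldimethylsilyloxy)-2,2,6-trimethylcyclohexanone | C[C@H]1C(=O)C(C)(C)C[C@H](O[Si](C)(C)C(C)(C)C)C1 | intermediate
5 | (4R)-4-(tert-butyldimethylsilyloxy)-2,6,6-trimethylcyclohex-1-en-1-yl trifluoromethanesulfonate | CC1=C(OS(=O)(=O)C(F)(F)F)C(C)(C)C[C@H](O[Si](C)(C)C(C)(C)C)C1 | intermediate
6 | 1,4-bis(trimethylsilyl)buta-1,3-diyne | C[Si](C)(C)C#CC#C[Si](C)(C)C | starting material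
7 | lithium 4-(trimethylsilyl)buta-1,3-diyn-1-ide | [Li]C#CC#C[Si](C)(C)C | intermediate
8 | [4-(trimethylsilyl)buta-1,3-diyn-1-yl]zinc bromide | Br[Zn]C#CC#C[Si](C)(C)C | intermediate
9 | tert-butyldimethyl{[(1R)-3,5,5-trimethyl-4-(4-trimethylsilylbuta-1,3-diyn-1-yl)cyclohex-3-en-1-yl]oxy}silane | CC1=C(C#CC#C[Si](C)(C)C)C(C)(C)C[C@H](O[Si](C)(C)C(C)(C)C)C1 | intermediate
10 | tert-butyl{[(1R)-4-(buta-1,3-diyn-1-yl)-3,5,5-trimethylcyclohex-3-en-1-yl]oxy}dimethylsilane | CC1=C(C#CC#C)C(C)(C)C[C@H](O[Si](C)(C)C(C)(C)C)C1 | intermediate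
11 | ethyl propiolate | C#CC(=O)OCC | starting material
12 | ethyl (Z)-3-iodoacrylate | CCOC(=O)/C=C\I | intermediate
13 | ethyl (E)-3-iodoacrylate | CCOC(=O)/C=C/I | intermediate
14 | (E)-alkenyldimethylalane, Al on c2, methyl on c1, alkynyl trans to Al | CC1=C(C#C/C(C)=C/[Al](C)C)C(C)(C)C[C@H](O[Si](C)(C)C(C)(C)C)C1 | intermediate
15 | (E)-alkenylzinc chloride, Zn on c2 | CC1=C(C#C/C(C)=C/[Zn]Cl)C(C)(C)C[C@H](O[Si](C)(C)C(C)(C)C)C1 | intermediate
16 | ethyl (2E,4E)-7-[(4R)-4-(tert-butyldimethylsilyloxy)-2,6,6-trimethylcyclohex-1-en-1-yl]-5-methylhepta-2,4-dien-6-ynoate | CC1=C(C#C/C(C)=C/C=C/C(=O)OCC)C(C)(C)C[C@H](O[Si](C)(C)C(C)(C)C)C1 | intermediate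
17 | (2E,4E)-7-[(4R)-4-(tert-butyldimethylsilyloxy)-2,6,6-trimethylcyclohex-1-en-1-yl]-5-methylhepta-2,4-dien-6-yn-1-ol | CC1=C(C#C/C(C)=C/C=C/CO)C(C)(C)C[C@H](O[Si](C)(C)C(C)(C)C)C1 | intermediate
18 | (2E,4E)-7-[(4R)-4-(tert-butyldimethylsilyloxy)-2,6,6-trimethylcyclohex-1-en-1-yl]-5-methylhepta-2,4-dien-6-ynal | CC1=C(C#C/C(C)=C/C=C/C=O)C(C)(C)C[C@H](O[Si](C)(C)C(C)(C)C)C1 | intermediate
19 | methyl (4R)-4-(tert-butyldimethylsilyloxy)-2,6,6-trimethylcyclohex-1-ene-1-carboxylate | CC1=C(C(=O)OC)C(C)(C)C[C@H](O[Si](C)(C)C(C)(C)C)C1 | intermediate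
20 | [(4R)-4-(tert-butyldimethylsilyloxy)-2,6,6-trimethylcyclohex-1-en-1-yl]methanol | CC1=C(CO)C(C)(C)C[C@H](O[Si](C)(C)C(C)(C)C)C1 | intermediate
21 | [(1R,4S,6R)-4-(tert-butyldimethylsilyloxy)-2,2,6-trimethyl-7-oxabicyclo[4.1.0]heptan-1-yl]methanol (oxirane anti to OTBS) | OC[C@@]12O[C@]1(C)C[C@@H](O[Si](C)(C)C(C)(C)C)CC2(C)C | intermediate
22 | (1S,4S,6R)-4-(tert-butyldimethylsilyloxy)-2,2,6-trimethyl-7-oxabicyclo[4.1.0]heptane-1-carbaldehyde | O=C[C@@]12O[C@]1(C)C[C@@H](O[Si](C)(C)C(C)(C)C)CC2(C)C | intermediate
23 | tert-butyl{[(1R,4S,6R)-1-ethynyl-2,2,6-trimethyl-7-oxabicyclo[4.1.0]heptan-4-yl]oxy}dimethylsilane | C#C[C@@]12O[C@]1(C)C[C@@H](O[Si](C)(C)C(C)(C)C)CC2(C)C | intermediate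
24 | tributyl{(E)-2-[(1S,4S,6R)-4-(tert-butyldimethylsilyloxy)-2,2,6-trimethyl-7-oxabicyclo[4.1.0]heptan-1-yl]ethenyl}stannane | CCCC[Sn](CCCC)(CCCC)/C=C/[C@@]12O[C@]1(C)C[C@@H](O[Si](C)(C)C(C)(C)C)CC2(C)C | intermediate
25 | (E)-3-methylpent-2-en-4-yn-1-ol | C#C/C(C)=C/CO | starting material
26 | 2-{[(2E)-3-methylpent-2-en-4-yn-1-yl]sulfanyl}-1,3-benzothiazole | C#C/C(C)=C/CSc1nc2ccccc2s1 | intermediate
27 | 2-{[(2E)-3-methylpent-2-en-4-yn-1-yl]sulfonyl}-1,3-benzothiazole | C#C/C(C)=C/CS(=O)(=O)c1nc2ccccc2s1 | intermediate
28 | propiolic acid | C#CC(=O)O | starting material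
29 | (E)-2,3-dibromoprop-2-enoic acid (β-Br cis to CO2H) | OC(=O)/C(Br)=C\Br | intermediate
30 | (2E,6E)-8-(1,3-benzothiazol-2-ylsulfonyl)-2-bromo-6-methylocta-2,6-dien-4-ynoic acid (alkynyl cis to CO2H) | OC(=O)/C(Br)=C\C#C/C(C)=C/CS(=O)(=O)c1nc2ccccc2s1 | intermediate
31 | (5Z)-5-[(2E)-4-(1,3-benzothiazol-2-ylsulfonyl)-2-methylbut-2-en-1-ylidene]-3-bromofuran-2(5H)-one | O=S(=O)(C/C=C(C)/C=C1C=C(Br)C(=O)O/1)c2nc3ccccc3s2 | intermediate
32 | (5Z)-5-[(2E)-4-(1,3-benzothiazol-2-ylsulfonyl)-2-methylbut-2-en-1-ylidene]-3-{(E)-2-[(1S,4S,6R)-4-(tert-butyldimethylsilyloxy)-2,2,6-trimethyl-7-oxabicyclo[4.1.0]heptan-1-yl]ethenyl}furan-2(5H)-one | O=S(=O)(C/C=C(C)/C=C1C=C(/C=C/[C@@]45O[C@]4(C)C[C@@H](O[Si](C)(C)C(C)(C)C)CC5(C)C)C(=O)O/1)c2nc3ccccc3s2 | intermediate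
33 | bis-silyl ether with Z geometry at c5=c6, all other alkenes as in 34 | CC1=C(C#C/C(C)=C/C=C/C=C\C=C(C)\C=C2C=C(/C=C/[C@@]34O[C@]3(C)C[C@@H](O[Si](C)(C)C(C)(C)C)CC4(C)C)C(=O)O\2)C(C)(C)C[C@H](O[Si](C)(C)C(C)(C)C)C1 | intermediate
34 | bis(tert-butyldimethylsilyl) ether of the target | CC1=C(C#C/C(C)=C/C=C/C=C/C=C(C)/C=C2C=C(/C=C/[C@@]34O[C@]3(C)C[C@@H](O[Si](C)(C)C(C)(C)C)CC4(C)C)C(=O)O/2)C(C)(C)C[C@H](O[Si](C)(C)C(C)(C)C)C1 | intermediate
35 | (5Z)-3-{(E)-2-[(1S,4S,6R)-4-hydroxy-2,2,6-trimethyl-7-oxabicyclo[4.1.0]heptan-1-yl]ethenyl}-5-{(2E,4E,6E,8E)-11-[(4R)-4-hydroxy-2,6,6-trimethylcyclohex-1-en-1-yl]-2,9-dimethylundeca-2,4,6,8-tetraen-10-yn-1-ylidene}furan-2(5H)-one | CC1=C(C#C/C(C)=C/C=C/C=C/C=C(C)/C=C2C=C(/C=C/[C@@]34O[C@]3(C)C[C@@H](O)CC4(C)C)C(=O)O/2)C(C)(C)C[C@H](O)C1 | target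

Total step count: 24.
Longest linear sequence: 13 steps (steps 1 to 4, 12 to 17, 22 to 24).

Steps most likely to fail

Step 9. Three processes could spoil it. AlMe3 may metalate the acidic diyne C-H instead of carbometalating. The terminal diyne may oligomerise during the slow addition. Residual AlMe3 may transfer methyl to the iodoacrylate. The fallback builds the same ester without any carbometalation and sets out from 5 and 25. Sonogashira coupling of the triflate with the purchased E-enynol (Pd(PPh3)4, CuI, iPr2NH, DMF) gives the ring A enynol F1, in which the c1=c2 geometry and the c1 methyl are bought in. MnO2 oxidation gives the ring A enynal F2. Horner-Wadsworth-Emmons olefination with triethyl phosphonoacetate (NaH, THF) then forms c3=c4 E-selectively and comes back to the route at 16.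

Step 23. The strong base or the extended carbanion may attack the lactone. The benzothiazolyl sulfone may self-condense by ipso substitution. The carbanion may add through a vinylogous position. The Z to E relaxation at c5=c6 may stay incomplete. The fallback changes the order of assembly so that the lactone never meets the amide base, and sets out from 18 and 27. Julia-Kocienski olefination of the aldehyde with the simple enyne sulfone, followed by the same equilibration, gives the ring A tetraenediyne F3 with a free terminal alkyne at c9. Tandem Sonogashira coupling and lactonisation with 29 closes the lactone on the complete ring A chain and gives the ring A bromobutenolide F4. Stille coupling with stannane 24 is then the last C-C bond formation and comes back to the route at 34.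

Step 21. A second coupling may occur at the α-bromide of the product. 6-endo closure to a pyranone may compete. Zerovalent palladium may ionise the allylic sulfone, and the amine may deprotonate and degrade the product. The fallback separates coupling from ring closure and hands the closure to silver, setting out from 27. tert-Butyl propiolate is brominated (Br2, LiBr, AcOH) to tert-butyl (E)-2,3-dibromoacrylate F5. Sonogashira coupling with 27 at 0 °C stops at the tert-butyl bromodienynoate F6, which cannot cyclise. CF3CO2H in CH2Cl2 frees acid 30, this time isolated. Catalytic AgNO3 in acetone effects the 5-exo-dig lactonisation in the absence of palladium and amine and comes back to the route at 31.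

Further compounds
F1 | step 9 | (2E)-5-[(4R)-4-(tert-butyldimethylsilyloxy)-2,6,6-trimethylcyclohex-1-en-1-yl]-3-methylpent-2-en-4-yn-1-ol | CC1=C(C#C/C(C)=C/CO)C(C)(C)C[C@H](O[Si](C)(C)C(C)(C)C)C1
F2 | step 9 | (2E)-5-[(4R)-4-(tert-butyldimethylsilyloxy)-2,6,6-trimethylcyclohex-1-en-1-yl]-3-methylpent-2-en-4-ynal | CC1=C(C#C/C(C)=C/C=O)C(C)(C)C[C@H](O[Si](C)(C)C(C)(C)C)C1
F3 | step 23 | tert-butyl{[(1R)-4-[(3E,5E,7E,9E)-3,10-dimethyldodeca-3,5,7,9-tetraene-1,11-diyn-1-yl]-3,5,5-trimethylcyclohex-3-en-1-yl]oxy}dimethylsilane | CC1=C(C#C/C(C)=C/C=C/C=C/C=C(C)/C#C)C(C)(C)C[C@H](O[Si](C)(C)C(C)(C)C)C1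
F4 | step 23 | (5Z)-3-bromo-5-{(2E,4E,6E,8E)-11-[(4R)-4-(tert-butyldimethylsilyloxy)-2,6,6-trimethylcyclohex-1-en-1-yl]-2,9-dimethylundeca-2,4,6,8-tetraen-10-yn-1-ylidene}furan-2(5H)-one | CC1=C(C#C/C(C)=C/C=C/C=C/C=C(C)/C=C2C=C(Br)C(=O)O/2)C(C)(C)C[C@H](O[Si](C)(C)C(C)(C)C)C1
F5 | step 21 | tert-butyl (E)-2,3-dibromoprop-2-enoate | CC(C)(C)OC(=O)/C(Br)=C\Br
F6 | step 21 | tert-butyl (2E,6E)-8-(1,3-benzothiazol-2-ylsulfonyl)-2-bromo-6-methylocta-2,6-dien-4-ynoate | CC(C)(C)OC(=O)/C(Br)=C\C#C/C(C)=C/CS(=O)(=O)c1nc2ccccc2s1
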